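**Retrosynthetic overview**
- Both CH2OH groups come from CHO groups by NaBH4 in the last step. The ring B catechol comes from its dimethyl ether (BBr3), so the benzylic alcohols never meet a Lewis acid.
- Key C–C disconnection: the ring A aryl–CH2 bond is made by a para-selective phenol Mannich reaction of a 2-aryloxy-3,6-dibromophenol with Me2N=CH2+ I−. The benzylic amine is then raised to CHO (Sommelet type).
- C–O disconnection: the diaryl ether comes from SNAr of 3,6-dibromo-2-(methoxymethoxy)phenol on 2-fluoro-3,4-dimethoxybenzaldehyde. The ring B bromine is added by electrophilic bromination after the coupling.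
- The ring A phenol comes from 2,5-dibromophenol by MOM protection, directed ortho-lithiation between OMOM and Br, then borylation/oxidation.
- No ring is built. Ring A (from 2,5-dibromophenol) and ring B (from the fluoroaldehyde) are bought as benzenes and joined in step 3.

**Assumption:** the SMILES has no stereocentre, and the diaryl ether axis is not configurationally stable because two of the four ortho groups are OH. The target is therefore treated as achiral and no stereocontrol step is needed.

**Step 1**
Reactants: 1 2,5-dibromophenol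
Product: 2 1,4-dibromo-2-(methoxymethoxy)benzene
Conditions: MOMCl (1.2 equiv), K2CO3 (2 equiv), acetone, 0 °C to rt
Reagents that add atoms: chloromethyl methyl ether (MOMCl), COCCl
Why: Williamson-type O-alkylation of an acidic phenol gives a base-stable MOM ether that directs the next lithiation and can later be removed without touching aryl methyl ethers.

**Step 2**
Reactants: 2 1,4-dibromo-2-(methoxymethoxy)benzene
Product: 5 3,6-dibromo-2-(methoxymethoxy)phenol, via aryllithium 3 (not isolated), via dimethyl arylboronate 4 (not isolated)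
Conditions: LiN(i-Pr)2 (1.1 equiv), THF, −78 °C, 45 min; B(OMe)3 (1.5 equiv), −78 °C to 0 °C; AcOH, 30% H2O2, 0 °C to rt
Reagents that add atoms: hydrogen peroxide, OO
Why: In this directed ortho-metalation the amide base removes the most acidic ring proton, the one flanked by OMOM and Br (no Br/Li exchange, no aryne at −78 °C), and borylation followed by oxidative 1,2-migration turns C–Li into C–OH.

**Step 3**
Reactants: 5 3,6-dibromo-2-(methoxymethoxy)phenol; 6 2-fluoro-3,4-dimethoxybenzaldehyde (1.2 equiv)
Product: 7 2-[3,6-dibromo-2-(methoxymethoxy)phenoxy]-3,4-dimethoxybenzaldehyde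
Conditions: Cs2CO3 (1.5 equiv), DMSO, 100 °C, N2, 18 h
Reagents that add atoms: none
Why: In this SNAr (addition–elimination) the fluoride ortho to the formyl group is displaced by the caesium phenoxide, while the unactivated C–Br bonds and the MOM ether stay inert to carbonate.

**Step 4**
Reactants: 7 2-[3,6-dibromo-2-(methoxymethoxy)phenoxy]-3,4-dimethoxybenzaldehyde
Product: 8 5-bromo-2-[3,6-dibromo-2-(methoxymethoxy)phenoxy]-3,4-dimethoxybenzaldehyde
Conditions: NBS (1.05 equiv), DMF, rt to 40 °C, dark
Reagents that add atoms: N-bromosuccinimide (NBS), O=C1CCC(=O)N1Br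
Why: Electrophilic aromatic bromination goes to C5 of ring B (ortho to the coplanar 4-OMe, para to the aryloxy oxygen, meta to CHO, as with 2,3,4-trimethoxybenzaldehyde), whereas ring A is deactivated by two Br and twisted O-substituents and neutral NBS spares the MOM group.

**Step 5**
Reactants: 8 5-bromo-2-[3,6-dibromo-2-(methoxymethoxy)phenoxy]-3,4-dimethoxybenzaldehyde
Product: 9 5-bromo-2-(3,6-dibromo-2-hydroxyphenoxy)-3,4-dimethoxybenzaldehyde
Conditions: 3 M HCl, THF, 50 °C
Reagents that add atoms: none
Why: Acid-catalysed acetal hydrolysis removes only the MOM group and leaves the methyl ethers, aryl bromides, diaryl ether and aldehyde untouched.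

**Step 6**
Reactants: 9 5-bromo-2-(3,6-dibromo-2-hydroxyphenoxy)-3,4-dimethoxybenzaldehyde
Product: 10 3,6-dibromo-2-[4-bromo-6-(1,3-dioxolan-2-yl)-2,3-dimethoxyphenoxy]phenol
Conditions: HOCH2CH2OH (5 equiv), TsOH·H2O (5 mol %), toluene, reflux, Dean–Stark
Reagents that add atoms: ethylene glycol, OCCO
Why: Acid-catalysed acetalisation with azeotropic water removal masks the formyl group and so removes the activation of ring B, which stops the neighbouring ring A phenoxide from shifting ring B to the other oxygen (Smiles rearrangement) once ring A becomes unsymmetrical in step 7.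

**Step 7 (key step)**
Reactants: 10 3,6-dibromo-2-[4-bromo-6-(1,3-dioxolan-2-yl)-2,3-dimethoxyphenoxy]phenol; 11 N,N-dimethylmethyleneiminium iodide (Eschenmoser's salt, 1.5 equiv)
Product: 12 3,6-dibromo-2-[4-bromo-6-(1,3-dioxolan-2-yl)-2,3-dimethoxyphenoxy]-4-[(dimethylamino)methyl]phenol
Conditions: K2CO3 (2 equiv), MeCN, 60 °C, 16 h; work-up at pH 7–8
Reagents that add atoms: none
Why: In this intermolecular phenol Mannich reaction the phenoxide of 10, acting as a vinylogous enolate, attacks the preformed iminium carbon through its para carbon because both ortho carbons are blocked by Br and OAr, which places the new C–CH2 bond exactly where the target needs it, and ring B has no free OH so it does not react; no stereocentre is formed.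

**Step 8**
Reactants: 12 3,6-dibromo-2-[4-bromo-6-(1,3-dioxolan-2-yl)-2,3-dimethoxyphenoxy]-4-[(dimethylamino)methyl]phenol
Product: 16 2,5-dibromo-3-(4-bromo-6-formyl-2,3-dimethoxyphenoxy)-4-hydroxybenzaldehyde, via amino aldehyde 13 (not isolated), via hexaminium acetate 14 (not isolated), via aldimine 15 (not isolated)
Conditions: hexamethylenetetramine (3 equiv), AcOH/H2O 1:1, reflux, 4 h; then 3 M HCl, reflux, 20 min
Reagents that add atoms: water, O
Why: In this Sommelet-type oxidation of a phenolic Mannich base, hot aqueous acid opens the dioxolane, the p-hydroxybenzylammonium loses Me2NH by way of the quinone methide, hexamethylenetetramine adds, hydride transfer to a methyleneiminium gives the aldimine, and hydrolysis gives the aldehyde with no phenoxide present.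

**Step 9**
Reactants: 16 2,5-dibromo-3-(4-bromo-6-formyl-2,3-dimethoxyphenoxy)-4-hydroxybenzaldehyde
Product: 17 2,5-dibromo-3-(4-bromo-6-formyl-2,3-dihydroxyphenoxy)-4-hydroxybenzaldehyde
Conditions: BBr3 (8 equiv), CH2Cl2, −78 °C to rt, 12 h; ice/H2O
Reagents that add atoms: none
Why: Lewis-acid O-demethylation cleaves both aryl methyl ethers by bromide attack on methyl, while the formyl groups, aryl bromides and diaryl ether survive, as they do for brominated veratraldehydes.

**Step 10**
Reactants: 17 2,5-dibromo-3-(4-bromo-6-formyl-2,3-dihydroxyphenoxy)-4-hydroxybenzaldehyde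
Product: 18 6-bromo-3-[2,5-dibromo-6-hydroxy-3-(hydroxymethyl)phenoxy]-4-(hydroxymethyl)benzene-1,2-diol (target)
Conditions: NaBH4 (6 equiv), THF/H2O 4:1, 0 °C to rt; 1 M HCl to pH 5 at 0 °C; no MeOH in work-up or chromatography
Reagents that add atoms: none
Why: Hydride reduction of both aldehydes works on free bromophenol aldehydes, the alcohol-free mildly acidic work-up avoids benzylic ether formation by way of quinone methides, and no stereocentre arises.

**Compound list**
1 | 2,5-dibromophenol | Oc1cc(Br)ccc1Br | starting material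
2 | 1,4-dibromo-2-(methoxymethoxy)benzene | COCOc1cc(Br)ccc1Br | intermediate
3 | [3,6-dibromo-2-(methoxymethoxy)phenyl]lithium | [Li]c1c(Br)ccc(Br)c1OCOC | intermediate (not isolated)
4 | dimethyl [3,6-dibromo-2-(methoxymethoxy)phenyl]boronate | COB(OC)c1c(Br)ccc(Br)c1OCOC | intermediate (not isolated)
5 | 3,6-dibromo-2-(methoxymethoxy)phenol | Oc1c(Br)ccc(Br)c1OCOC | intermediate
6 | 2-fluoro-3,4-dimethoxybenzaldehyde | COc1ccc(C=O)c(F)c1OC | starting material
7 | 2-[3,6-dibromo-2-(methoxymethoxy)phenoxy]-3,4-dimethoxybenzaldehyde | COCOc1c(Br)ccc(Br)c1Oc1c(C=O)ccc(OC)c1OC | intermediate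
8 | 5-bromo-2-[3,6-dibromo-2-(methoxymethoxy)phenoxy]-3,4-dimethoxybenzaldehyde | COCOc1c(Br)ccc(Br)c1Oc1c(C=O)cc(Br)c(OC)c1OC | intermediate
9 | 5-bromo-2-(3,6-dibromo-2-hydroxyphenoxy)-3,4-dimethoxybenzaldehyde | Oc1c(Br)ccc(Br)c1Oc1c(C=O)cc(Br)c(OC)c1OC | intermediate
10 | 3,6-dibromo-2-[4-bromo-6-(1,3-dioxolan-2-yl)-2,3-dimethoxyphenoxy]phenol | Oc1c(Br)ccc(Br)c1Oc1c(C2OCCO2)cc(Br)c(OC)c1OC | intermediate
11 | N,N-dimethylmethyleneiminium iodide (Eschenmoser's salt) | C=[N+](C)C.[I-] | starting material
12 | 3,6-dibromo-2-[4-bromo-6-(1,3-dioxolan-2-yl)-2,3-dimethoxyphenoxy]-4-[(dimethylamino)methyl]phenol | CN(C)Cc1cc(Br)c(O)c(Oc2c(C3OCCO3)cc(Br)c(OC)c2OC)c1Br | intermediate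
13 | 5-bromo-2-{2,5-dibromo-3-[(dimethylamino)methyl]-6-hydroxyphenoxy}-3,4-dimethoxybenzaldehyde | CN(C)Cc1cc(Br)c(O)c(Oc2c(C=O)cc(Br)c(OC)c2OC)c1Br | intermediate (not isolated)
14 | 1-{[2,5-dibromo-3-(4-bromo-6-formyl-2,3-dimethoxyphenoxy)-4-hydroxyphenyl]methyl}-1,3,5,7-tetraazaadamantan-1-ium acetate | C1N2CN3CN1C[N+](C2)(C3)Cc1cc(Br)c(O)c(Oc2c(C=O)cc(Br)c(OC)c2OC)c1Br.CC(=O)[O-] | intermediate (not isolated)
15 | 5-bromo-2-[2,5-dibromo-6-hydroxy-3-(iminomethyl)phenoxy]-3,4-dimethoxybenzaldehyde | N=Cc1cc(Br)c(O)c(Oc2c(C=O)cc(Br)c(OC)c2OC)c1Br | intermediate (not isolated)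
16 | 2,5-dibromo-3-(4-bromo-6-formyl-2,3-dimethoxyphenoxy)-4-hydroxybenzaldehyde | O=Cc1cc(Br)c(O)c(Oc2c(C=O)cc(Br)c(OC)c2OC)c1Br | intermediate
17 | 2,5-dibromo-3-(4-bromo-6-formyl-2,3-dihydroxyphenoxy)-4-hydroxybenzaldehyde | O=Cc1cc(Br)c(O)c(Oc2c(C=O)cc(Br)c(O)c2O)c1Br | intermediate
18 | 6-bromo-3-[2,5-dibromo-6-hydroxy-3-(hydroxymethyl)phenoxy]-4-(hydroxymethyl)benzene-1,2-diol | OCc1cc(Br)c(O)c(Oc2c(CO)cc(Br)c(O)c2O)c1Br | target

**Total step count:** 10. **Longest linear sequence:** 10 steps (1 to 18); 6 and 11 are bought.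

**Three steps most likely to fail**

**Step 3** (SNAr between two di-ortho-substituted partners, with a donor-substituted aryl fluoride). The fallback replaces addition–elimination by copper catalysis; it sets out from 5 and comes back at 7. Commercial isovanillin is iodinated at C2 (ICl, pyridine/dioxane) to 3-hydroxy-2-iodo-4-methoxybenzaldehyde F1. This is O-methylated (MeI, K2CO3, DMF) to 2-iodo-3,4-dimethoxybenzaldehyde F2. F2 is then coupled with 5 under Ullmann-type conditions (CuI 10 mol %, picolinic acid 20 mol %, K3PO4, DMSO, 85 °C). The carbon–iodine bond ortho to CHO reacts well before the hindered C–Br bonds of 5.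

**Step 7** (the dibrominated phenoxide may be too weak a carbon nucleophile for the iminium salt). The fallback moves to a strongly acidic medium and a direct formylation; it sets out from 9 and comes back at 16, skipping steps 6 to 8. Compound 9 is heated with hexamethylenetetramine in CF3CO2H at reflux and then hydrolysed with aqueous HCl (Duff reaction). This method para-formylates 2,6-dihalophenols. No acetal is needed because no phenoxide exists in this medium. New compounds on this way: none F0.

**Step 8** (the electron-poor Mannich base may ionise too slowly for the Sommelet-type oxidation). The fallback exchanges nitrogen for oxygen first and oxidises afterwards; it sets out from 12 and comes back at 16.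
- Refluxing Ac2O converts 12 into {4-acetoxy-2,5-dibromo-3-[4-bromo-6-(1,3-dioxolan-2-yl)-2,3-dimethoxyphenoxy]phenyl}methyl acetate F3.
- Dilute LiOH in THF/H2O at 0 °C gives 3,6-dibromo-2-[4-bromo-6-(1,3-dioxolan-2-yl)-2,3-dimethoxyphenoxy]-4-(hydroxymethyl)phenol F4.
- MnO2 in CH2Cl2 oxidises the benzylic alcohol to 2,5-dibromo-3-[4-bromo-6-(1,3-dioxolan-2-yl)-2,3-dimethoxyphenoxy]-4-hydroxybenzaldehyde F5.
- 1 M HCl in THF opens the dioxolane to give 16.

**Further compounds**
F1 | step 3 | 3-hydroxy-2-iodo-4-methoxybenzaldehyde | COc1ccc(C=O)c(I)c1O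
F2 | step 3 | 2-iodo-3,4-dimethoxybenzaldehyde | COc1ccc(C=O)c(I)c1OC
F0 | step 7 | none | none
F3 | step 8 | {4-acetoxy-2,5-dibromo-3-[4-bromo-6-(1,3-dioxolan-2-yl)-2,3-dimethoxyphenoxy]phenyl}methyl acetate | CC(=O)OCc1cc(Br)c(OC(C)=O)c(Oc2c(C3OCCO3)cc(Br)c(OC)c2OC)c1Br
F4 | step 8 | 3,6-dibromo-2-[4-bromo-6-(1,3-dioxolan-2-yl)-2,3-dimethoxyphenoxy]-4-(hydroxymethyl)phenol | OCc1cc(Br)c(O)c(Oc2c(C3OCCO3)cc(Br)c(OC)c2OC)c1Br
F5 | step 8 | 2,5-dibromo-3-[4-bromo-6-(1,3-dioxolan-2-yl)-2,3-dimethoxyphenoxy]-4-hydroxybenzaldehyde | O=Cc1cc(Br)c(O)c(Oc2c(C3OCCO3)cc(Br)c(OC)c2OC)c1Br
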